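**Plan**
1. Cuts: the two aryl acetates of the last intermediate are only masks. Behind them ring A is opened at C4–C5 and O1–C2. Next the bond between the bridge CH2 and C3 is cut, and then the C–CH2, C–prenyl and C–acyl bonds on ring B, back to 5-methoxyresorcinol.
2. Enabling feature: in ring A (O1, C2–C6) the run C2–C3–C4 is a malonyl unit whose middle carbon C3 carries the CH2 bridge to ring B. C5(CH3)–C6(C2H5)–O1 is the enol form of symmetrical pentan-3-one, so two fragments at the correct oxidation level can be joined 3 + 3.
3. Forward: ring B is bought and its three free carbons are filled in the order isobutyryl, prenyl, aminomethyl. The amine is exchanged for diallyl malonate through a quinone methide, and acetylation, deallylation and chlorination then give the arylmethylmalonyl dichloride.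
4. Ring A is the only ring made. It closes in one operation from that dichloride and the silyl enol ether of pentan-3-one, and methanolysis of the acetates ends the route.
5. Stereochemistry: the target has no stereocentre and no stereodefined double bond, so nothing has to be set. The enol ether geometry is erased in the aromatic pyranone.

Key step: step 9

Remark: the pyranone is drawn throughout as its 4-hydroxy-2-pyranone tautomer, as in the target SMILES. The enol ether is drawn as the expected Z isomer, but either isomer would serve.

**Step 1**
Reactants: 1 5-methoxybenzene-1,3-diol; 2 2-methylpropanenitrile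
Product: 4 1-(2,4-dihydroxy-6-methoxyphenyl)-2-methylpropan-1-one, via ketiminium chloride 3 (not isolated)
Conditions: ZnCl2, HCl (g), Et2O, 0 °C; then H2O, reflux
Reagents that add atoms: water, O
Why: Houben–Hoesch acylation: the protonated nitrile attacks the electron-rich ring mainly at C4/C6 (two equivalent sites, each para to a free OH) rather than at C2, hydrolysis of salt 3 gives the ketone, the ZnCl2/HCl medium should spare the methyl ether next to the new carbonyl where AlCl3 might cleave it, and the minor 2,6-dihydroxy-4-methoxy isomer is removed by chromatography.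

**Step 2**
Reactants: 4 1-(2,4-dihydroxy-6-methoxyphenyl)-2-methylpropan-1-one; 5 1-bromo-3-methylbut-2-ene
Product: 6 1-[2,4-dihydroxy-6-methoxy-3-(3-methylbut-2-enyl)phenyl]-2-methylpropan-1-one
Conditions: KOH (aq), 5 (1.0 equiv), 0 °C → rt
Reagents that add atoms: none
Why: Nuclear C-prenylation of an ambident phenoxide: water hydrogen-bonds the oxygen anions so that the soft allylic bromide is taken up at carbon in an SN2 sense, preferentially at C3 between the two oxygens as is usual for resacetophenone- and phloracylphenone-type substrates, and one equivalent of 5 at low temperature limits double alkylation.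

**Step 3**
Reactants: 6 1-[2,4-dihydroxy-6-methoxy-3-(3-methylbut-2-enyl)phenyl]-2-methylpropan-1-one
Product: 7 1-[3-[(dimethylamino)methyl]-4,6-dihydroxy-2-methoxy-5-(3-methylbut-2-enyl)phenyl]-2-methylpropan-1-one
Conditions: 37% aq. CH2O, 40% aq. Me2NH (both in excess), EtOH, 0 °C → rt
Reagents that add atoms: formaldehyde, C=O; dimethylamine, CNC
Why: Phenol Mannich reaction: the iminium ion attacks the single unsubstituted ring carbon, which is ortho to the free 4-OH and far more nucleophilic than the hindered tertiary alpha carbon of the ketone, and the mild aqueous medium does not touch the prenyl group.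

**Step 4**
Reactants: 7 1-[3-[(dimethylamino)methyl]-4,6-dihydroxy-2-methoxy-5-(3-methylbut-2-enyl)phenyl]-2-methylpropan-1-one; 8 diallyl propanedioate
Product: 11 diallyl 2-[[2,4-dihydroxy-6-methoxy-5-(2-methylpropanoyl)-3-(3-methylbut-2-enyl)phenyl]methyl]propanedioate, via benzylic trimethylammonium iodide 9 (not isolated), via ortho-quinone methide 10 (not isolated)
Conditions: MeI (1.05 equiv), THF, rt; then added to 8 (4 equiv)/NaH (3.5 equiv), THF–DMF, 0 °C → rt; aq. NH4Cl
Reagents that add atoms: none
Why: Alkylation of a malonate by a quaternised phenolic Mannich base: deprotonation of the phenol expels NMe3 to give quinone methide 10, the excess malonate anion adds in a Michael sense to its exocyclic CH2, and the phenoxide left next to the side chain lies para to the acyl group (a vinylogous carboxylate), so it should be too poor a nucleophile to lactonise on an allyl ester at or below room temperature.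

**Step 5**
Reactants: 11 diallyl 2-[[2,4-dihydroxy-6-methoxy-5-(2-methylpropanoyl)-3-(3-methylbut-2-enyl)phenyl]methyl]propanedioate
Product: 12 diallyl 2-[[2,4-diacetoxy-6-methoxy-5-(2-methylpropanoyl)-3-(3-methylbut-2-enyl)phenyl]methyl]propanedioate
Conditions: Ac2O, pyridine, DMAP (cat.), CH2Cl2, 0 °C → rt
Reagents that add atoms: acetic anhydride, CC(=O)OC(C)=O
Why: DMAP-catalysed O-acetylation caps both phenols, the chelated one included, so that neither can attack the acid chlorides made later, while pyridine is too weak a base to enolise and acylate the malonate.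

**Step 6**
Reactants: 12 diallyl 2-[[2,4-diacetoxy-6-methoxy-5-(2-methylpropanoyl)-3-(3-methylbut-2-enyl)phenyl]methyl]propanedioate
Product: 13 2-[[2,4-diacetoxy-6-methoxy-5-(2-methylpropanoyl)-3-(3-methylbut-2-enyl)phenyl]methyl]propanedioic acid
Conditions: Pd(PPh3)4 (5 mol %), HCO2H, Et3N, THF, rt
Reagents that add atoms: none
Why: Tsuji–Trost-type deallylation: zerovalent palladium ionises both allyl esters and formate reduces the pi-allyl complexes to propene with loss of CO2, this non-nucleophilic scavenger spares the aryl acetates that morpholine or pyrrolidine would aminolyse, the prenyl group has no leaving group to ionise, and at room temperature the malonic acid should not decarboxylate.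

**Step 7**
Reactants: 13 2-[[2,4-diacetoxy-6-methoxy-5-(2-methylpropanoyl)-3-(3-methylbut-2-enyl)phenyl]methyl]propanedioic acid
Product: 14 2-[[2,4-diacetoxy-6-methoxy-5-(2-methylpropanoyl)-3-(3-methylbut-2-enyl)phenyl]methyl]propanedioyl dichloride
Conditions: (COCl)2, DMF (cat.), CH2Cl2, 0 °C → rt; volatiles removed cold, used crude
Reagents that add atoms: oxalyl chloride, O=C(Cl)C(=O)Cl
Why: Acid chloride formation through the Vilsmeier-type chloroiminium salt works below room temperature with only gaseous by-products, conditions that trisubstituted alkenes in unsaturated acids routinely survive, and immediate use of the crude dichloride avoids loss of HCl on storage.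

**Step 8**
Reactants: 15 pentan-3-one
Product: 16 (Z)-trimethyl(pent-2-en-3-yloxy)silane
Conditions: TMSOTf, Et3N, Et2O, 0 °C → rt; distillation
Reagents that add atoms: trimethylsilyl trifluoromethanesulfonate, C[Si](C)(C)OS(=O)(=O)C(F)(F)F
Why: Soft enolisation and O-silylation: the ketone is symmetrical, so only one constitutional enol ether can form, the Z isomer should predominate, and its geometry has no consequence later.

**Step 9**
Reactants: 14 2-[[2,4-diacetoxy-6-methoxy-5-(2-methylpropanoyl)-3-(3-methylbut-2-enyl)phenyl]methyl]propanedioyl dichloride; 16 (Z)-trimethyl(pent-2-en-3-yloxy)silane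
Product: 18 3-[[2,4-diacetoxy-6-methoxy-5-(2-methylpropanoyl)-3-(3-methylbut-2-enyl)phenyl]methyl]-6-ethyl-4-hydroxy-5-methyl-2H-pyran-2-one, via acyclic 3,5-dioxoheptanoyl chloride 17 (not isolated)
Conditions: 16 (slight excess), Et2O–CH2Cl2, −78 °C → rt, slow argon stream, no base
Reagents that add atoms: none
Why: The nucleophilic CH carbon of enol ether 16 adds to one acid chloride of 14 and Me3SiCl is lost, which forms the C4–C5 bond and gives the acyclic acid chloride 17. The enol oxygen of its ethyl ketone then attacks the remaining acid chloride (O1–C2 bond, 6-exo-trig closure of ring A), HCl leaves, and tautomerisation to the aromatic 4-hydroxy-2-pyranone makes the sequence irreversible. The closest known reaction type is the Effenberger-type pyranone synthesis from malonyl dichlorides, 2-substituted ones included, and ketone silyl enol ethers. No stereocentre is created, because both sp3 centres of 17 are planarised in 18 and the enol ether geometry is lost with them. The selectivity needed is O-closure over a second C-acylation at the CH2 of the ethyl group (which would lead to a cyclohexanetrione), and it is secured by the absence of base and Lewis acid, the low temperature and the conjugated enol of 17, which places its oxygen rather than a carbon within reach of the acid chloride. Aryl acetates, aryl ketone and methyl ether are inert to acid chlorides, and HCl is carried off in the argon stream or taken up by the slight excess of 16 before it can add to the prenyl double bond.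

**Step 10**
Reactants: 18 3-[[2,4-diacetoxy-6-methoxy-5-(2-methylpropanoyl)-3-(3-methylbut-2-enyl)phenyl]methyl]-6-ethyl-4-hydroxy-5-methyl-2H-pyran-2-one
Product: 19 3-[[2,4-dihydroxy-6-methoxy-5-(2-methylpropanoyl)-3-(3-methylbut-2-enyl)phenyl]methyl]-6-ethyl-4-hydroxy-5-methyl-2H-pyran-2-one (target)
Conditions: K2CO3, MeOH, 0 °C, argon; then aq. citric acid
Reagents that add atoms: none
Why: Base-mediated transesterification of aryl acetates: methoxide cleaves the two activated phenyl esters quickly, the pyranone is present as its delocalised 4-oxido anion and so resists ring opening, short cold exposure avoids base-induced scrambling of the methylene bridge, and mild acidification returns the neutral target without cyclising the prenyl phenol to a chroman.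

**Compound list**
1 | 5-methoxybenzene-1,3-diol | COc1cc(O)cc(O)c1 | starting material
2 | 2-methylpropanenitrile | CC(C)C#N | starting material
3 | 1-(2,4-dihydroxy-6-methoxyphenyl)-2-methylpropan-1-iminium chloride | COc1cc(O)cc(O)c1C(=[NH2+])C(C)C.[Cl-] | intermediate
4 | 1-(2,4-dihydroxy-6-methoxyphenyl)-2-methylpropan-1-one | COc1cc(O)cc(O)c1C(=O)C(C)C | intermediate
5 | 1-bromo-3-methylbut-2-ene | CC(C)=CCBr | starting material
6 | 1-[2,4-dihydroxy-6-methoxy-3-(3-methylbut-2-enyl)phenyl]-2-methylpropan-1-one | COc1cc(O)c(CC=C(C)C)c(O)c1C(=O)C(C)C | intermediate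
7 | 1-[3-[(dimethylamino)methyl]-4,6-dihydroxy-2-methoxy-5-(3-methylbut-2-enyl)phenyl]-2-methylpropan-1-one | COc1c(CN(C)C)c(O)c(CC=C(C)C)c(O)c1C(=O)C(C)C | intermediate
8 | diallyl propanedioate | C=CCOC(=O)CC(=O)OCC=C | starting material
9 | [2,4-dihydroxy-6-methoxy-5-(2-methylpropanoyl)-3-(3-methylbut-2-enyl)phenyl]methyl-trimethylammonium iodide | COc1c(C[N+](C)(C)C)c(O)c(CC=C(C)C)c(O)c1C(=O)C(C)C.[I-] | intermediate
10 | 3-hydroxy-5-methoxy-6-methylidene-4-(2-methylpropanoyl)-2-(3-methylbut-2-enyl)cyclohexa-2,4-dien-1-one | C=C1C(=O)C(CC=C(C)C)=C(O)C(C(=O)C(C)C)=C1OC | intermediate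
11 | diallyl 2-[[2,4-dihydroxy-6-methoxy-5-(2-methylpropanoyl)-3-(3-methylbut-2-enyl)phenyl]methyl]propanedioate | C=CCOC(=O)C(Cc1c(O)c(CC=C(C)C)c(O)c(C(=O)C(C)C)c1OC)C(=O)OCC=C | intermediate
12 | diallyl 2-[[2,4-diacetoxy-6-methoxy-5-(2-methylpropanoyl)-3-(3-methylbut-2-enyl)phenyl]methyl]propanedioate | C=CCOC(=O)C(Cc1c(OC(C)=O)c(CC=C(C)C)c(OC(C)=O)c(C(=O)C(C)C)c1OC)C(=O)OCC=C | intermediate
13 | 2-[[2,4-diacetoxy-6-methoxy-5-(2-methylpropanoyl)-3-(3-methylbut-2-enyl)phenyl]methyl]propanedioic acid | OC(=O)C(Cc1c(OC(C)=O)c(CC=C(C)C)c(OC(C)=O)c(C(=O)C(C)C)c1OC)C(=O)O | intermediate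
14 | 2-[[2,4-diacetoxy-6-methoxy-5-(2-methylpropanoyl)-3-(3-methylbut-2-enyl)phenyl]methyl]propanedioyl dichloride | O=C(Cl)C(Cc1c(OC(C)=O)c(CC=C(C)C)c(OC(C)=O)c(C(=O)C(C)C)c1OC)C(=O)Cl | intermediate
15 | pentan-3-one | CCC(=O)CC | starting material
16 | (Z)-trimethyl(pent-2-en-3-yloxy)silane | C/C=C(/CC)O[Si](C)(C)C | intermediate
17 | 2-[[2,4-diacetoxy-6-methoxy-5-(2-methylpropanoyl)-3-(3-methylbut-2-enyl)phenyl]methyl]-4-methyl-3,5-dioxoheptanoyl chloride (stereoisomer and enol mixture, both centres vanish in 18) | CCC(=O)C(C)C(=O)C(Cc1c(OC(C)=O)c(CC=C(C)C)c(OC(C)=O)c(C(=O)C(C)C)c1OC)C(=O)Cl | intermediate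
18 | 3-[[2,4-diacetoxy-6-methoxy-5-(2-methylpropanoyl)-3-(3-methylbut-2-enyl)phenyl]methyl]-6-ethyl-4-hydroxy-5-methyl-2H-pyran-2-one | CCc1oc(=O)c(Cc2c(OC(C)=O)c(CC=C(C)C)c(OC(C)=O)c(C(=O)C(C)C)c2OC)c(O)c1C | intermediate
19 | 3-[[2,4-dihydroxy-6-methoxy-5-(2-methylpropanoyl)-3-(3-methylbut-2-enyl)phenyl]methyl]-6-ethyl-4-hydroxy-5-methyl-2H-pyran-2-one | CCc1oc(=O)c(Cc2c(O)c(CC=C(C)C)c(O)c(C(=O)C(C)C)c2OC)c(O)c1C | target

Total step count: 10.
Longest linear sequence: 9 (steps 1–7, 9, 10). Step 8 is a one-step side branch.

**Steps most likely to fail**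

Step 9 (pyranone annulation).
- What may go wrong: the reaction may stall at O-acylation of the enol ether. The hindered dichloride may lose HCl and oligomerise before it is intercepted. HCl may add across the prenyl double bond. Carbon instead of oxygen may close the ring.
- Fallback: ring A is built first and the bridge last. Enol ether 16 is combined with unsubstituted malonyl dichloride (Et2O, −78 °C → rt), the parent case of the same annulation. This passes through 4-methyl-3,5-dioxoheptanoyl chloride F1 to 6-ethyl-4-hydroxy-5-methyl-2H-pyran-2-one F2.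
- F2 and Mannich base 7 are then warmed together in dioxane. The acidic pyranone protonates the amine, dimethylamine leaves to give quinone methide 10, and C3 of the pyranone adds to its CH2.
- The fallback sets out from 16 and 7 and comes back to the route at target 19. It needs no phenol protection and no acid chloride beside the prenyl group.

Step 4 (malonate alkylation through the quinone methide).
- What may go wrong: quaternisation may be accompanied by O-methylation of the acidic phenol. The quinone methide may be captured by a phenoxide or by itself instead of the malonate. The phenoxide next to the new side chain may lactonise on an allyl ester.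
- Fallback: the polarity of the bridge-forming bond is reversed. Malonate 8 is methylenated (paraformaldehyde, diisopropylammonium trifluoroacetate, THF, reflux; Knoevenagel-type condensation) to diallyl 2-methylidenepropanedioate F3.
- Prenyl ketone 6 then adds through its free ring carbon to this acceptor (Et3N cat., CH2Cl2, 0 °C). This is a Friedel–Crafts-type Michael addition of the kind known for acylphloroglucinols and alkylidene 1,3-dicarbonyl compounds.
- The fallback sets out from 6 and 8, needs neither MeI nor stoichiometric base, and comes back to the route at 11.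

Step 2 (C-prenylation).
- What may go wrong: alkylation of the ambident phenoxide may be poorly selective. O-prenylation, attack at C5 instead of C3, and double prenylation with dearomatisation all compete. The acylation before it has a regiochemical question of its own.
- Fallback: the substitution pattern is fixed by directed ortho-metalation on a symmetrical ring. Diol 1 is protected (MOMCl, i-Pr2NEt, CH2Cl2) as 1-methoxy-3,5-bis(methoxymethoxy)benzene F4.
- n-BuLi (THF, 0 °C) removes the proton between the two MOM ethers to give [4-methoxy-2,6-bis(methoxymethoxy)phenyl]lithium F5. Bromide 5 alkylates it to 5-methoxy-1,3-bis(methoxymethoxy)-2-(3-methylbut-2-enyl)benzene F6, in which the two remaining ring positions are equivalent.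
- A second lithiation (n-BuLi, TMEDA, THF) gives [6-methoxy-2,4-bis(methoxymethoxy)-3-(3-methylbut-2-enyl)phenyl]lithium F7. The Weinreb amide N-methoxy-N,2-dimethylpropanamide converts it into 1-[6-methoxy-2,4-bis(methoxymethoxy)-3-(3-methylbut-2-enyl)phenyl]-2-methylpropan-1-one F8.
- Brief treatment with catalytic HCl in MeOH removes both MOM groups.
- The fallback sets out from 1 and 5, bypasses steps 1 and 2, and comes back to the route at 6.

**Further compounds**
F1 | step 9 | 4-methyl-3,5-dioxoheptanoyl chloride | CCC(=O)C(C)C(=O)CC(=O)Cl
F2 | step 9 | 6-ethyl-4-hydroxy-5-methyl-2H-pyran-2-one | CCc1oc(=O)cc(O)c1C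
F3 | step 4 | diallyl 2-methylidenepropanedioate | C=CCOC(=O)C(=C)C(=O)OCC=C
F4 | step 2 | 1-methoxy-3,5-bis(methoxymethoxy)benzene | COCOc1cc(OC)cc(OCOC)c1
F5 | step 2 | [4-methoxy-2,6-bis(methoxymethoxy)phenyl]lithium | [Li]c1c(OCOC)cc(OC)cc1OCOC
F6 | step 2 | 5-methoxy-1,3-bis(methoxymethoxy)-2-(3-methylbut-2-enyl)benzene | COCOc1cc(OC)cc(OCOC)c1CC=C(C)C
F7 | step 2 | [6-methoxy-2,4-bis(methoxymethoxy)-3-(3-methylbut-2-enyl)phenyl]lithium | [Li]c1c(OC)cc(OCOC)c(CC=C(C)C)c1OCOC
F8 | step 2 | 1-[6-methoxy-2,4-bis(methoxymethoxy)-3-(3-methylbut-2-enyl)phenyl]-2-methylpropan-1-one | COCOc1cc(OC)c(C(=O)C(C)C)c(OCOC)c1CC=C(C)C
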